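## Structural features

The target is a single cyclohexene ring (C1–C6) whose only carbon branch is C7, a benzoyloxymethyl group on the alkene carbon C3; C2 is the alkene CH. Four contiguous oxygen-bearing stereocentres occupy the saturated half of the ring: C4 (free allylic OH), C5 (benzoate), C6 (free OH) and C1 (allylic methyl ether). In this numbering the target is (1S,4R,5R,6R): the C4 and C5 oxygens are cis, C6–O is trans to C5–O, and C1–O is trans to C6–O. The fragile points are the two benzoates, each within reach of a free hydroxyl (acyl migration under base), and the allylic C–O bonds at C1, C4 and C7. The real difficulty is not the seven-carbon skeleton but fixing the oxygen tetrad in one absolute sense and telling five oxygens apart (one ether, two esters, two free hydroxyls). The key step exploits that C4 and C5 are neighbouring carbinol carbons with cis oxygens, C4 being allylic to C2=C3. Both can therefore be formyl carbons of an open chain, C4 as the carbonyl of a Z-enal that the alkene holds close to C5. The remaining pair C1/C6 is syn in the open chain with one oxygen methylated, which is the pattern a (Z)-γ-methoxyallyl addition to an aldehyde delivers.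

## Logic of the disconnections

21 to 20: the O7–benzoyl bond is cut first. A C7 acyloxy group cannot be carried through the reductive ring closure, and the primary allylic hydroxyl is the easiest of three to acylate selectively. The last step then needs only 17. The forward step must stop at the primary oxygen and must not move the C5 benzoate.

20 to 19: the O6–Si and O7–Si bonds are restored. One kind of protecting group covers the two oxygens that stay masked through ring closure, so one deprotection frees both. The forward step needs non-basic conditions because the C5 benzoate is flanked by hydroxyls.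

19 to 16 and 17 (through 18): the O5–benzoyl bond is cut. O4 and O5 arise together and can be told apart only afterwards; their cis arrangement (one equatorial, one pseudoaxial) is the handle. This leaves 16, a diol with every other oxygen capped. The forward step must acylate the equatorial O5 only.

16 to 15: the C4–C5 ring bond is cut, both carbons becoming formyl carbons. They are adjacent, both oxygenated and cis, and the cut opens the ring to a chain with only two adjacent stereocentres. One ring and two stereocentres are removed. The forward step must give the cis diol anti to O6, keep the Z alkene, and favour carbonyl–carbonyl coupling over other reductions.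

15 to 14 to 13: no skeletal bond is cut; the two C=O groups are traced to primary alcohols and these to two 4-methoxybenzyl ethers. The dialdehyde is too labile to carry, and one shared protecting group on O4 and O5 means one deprotection and one oxidation. The forward steps need an oxidation free of amine base and an ether cleavage that spares the alkene, the silyl ethers and the methyl ether.

13 to 12 to 11: the O7–Si bond is removed and C7 is raised to the ester level. The carbonyl carbon of an olefination reagent ends up trans to the chain, which is where C7 stands relative to C1. The forward steps need a clean 1,2-reduction and retention of alkene geometry.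

11 to 7 and 10: the C2=C3 double bond is cut. It is the only C=C bond and divides the molecule into the stereodefined four-carbon piece and the C3/C4/C7 piece. The route becomes convergent. The forward step must be E-selective under a base mild enough to leave C1 untouched.

10 to 8 and 9: the C4–O bond is cut (conjugate addition in the forward sense). Two simple materials result. The forward step must give mono-addition without oligomerisation.

7 to 6 to 5: the C2 formyl group is traced to a vinyl group (one carbon lost) and the O6–Si bond is removed. A vinyl group is what an allylation leaves behind. The cleavage must spare the electron-rich arene and the α-stereocentre.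

5 to 1 and 2 (through 3 and 4): the C1–C6 bond is cut. It joins the two remaining stereocentres, and the methyl ether comes in with 1. Two achiral materials remain. The forward step needs a Z-configured allyl unit and reagent control of the aldehyde face.

## Other disconnections considered

Alternative 1: The cut is at the C4–O and C5–O bonds, tracing the ring back to an arene. In the forward key step, whole cells expressing toluene dioxygenase oxidise ethyl benzoate A2 across its 2,3-bond with oxygen from air to the cis-dienediol A1. No ring closes; the benzene ring becomes C1–C6 and the ester carbon becomes C7.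
- In favour: one operation should deliver the carbocycle, C7 and the cis C4/C5 diol as a single enantiomer of the sense needed here. The double bond remote from the ester (future C1=C6) is placed for epoxidation anti to the protected diol and allylic methanolysis at C1, which would give the trans C6–OH/C1–OMe pair.
- Against it here: fermentation equipment and a recombinant strain are needed, and ester-bearing arenes are slower substrates than halobenzenes. A1 is prone to rearomatisation and dimerisation. The ester must still be reduced and O4 told apart from O5, the same problem as step 11 of the chosen plan. Only one enantiomeric series is available.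
- Comparison: structurally both plans secure the cis C4/C5 pair, one from an enzyme face, the other from a metal chelate. Mechanistically the enzymatic step has no radical intermediates and no leaving-group hazards. In enantiopurity and probably in step count Alternative 1 is the better of the two. The chosen plan is better in needing only flask chemistry, in reaching either enantiomer by choice of pinene antipode, and in carrying the methyl ether from the first step.

Alternative 2: The cut is at C3–C4 and C5–C6. In the forward key step, furfuryl benzoate A4 (diene carbons C3, C2, C1, C6) and vinylene carbonate A5 (C4, C5) undergo a thermal endo [4+2] cycloaddition to the oxygen-bridged adduct A3.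
- In favour: two C–C bonds, the ring and C7 with its benzoate come from two achiral bulk chemicals. In the endo adduct the carbonate oxygens are anti to the bridge oxygen, which is the C4/C5 cis, C5/C6 trans pattern. An anti SN2′ methanolysis at C1 with cleavage of the C3–O bridge bond would place C1–OMe trans to C6–OH and move the alkene to C2=C3.
- Against it here: A3 is racemic, so a resolution or an enantioselective bridge opening is needed. Furan cycloadditions are reversible and tend to give endo/exo mixtures under forcing conditions. The bridge must open at the substituted bridgehead and not at C6, in competition with aromatisation. Carbonate removal beside a benzoate and the later O5 acylation are chemoselectivity problems.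
- Comparison: in step and atom economy Alternative 2 is the better plan. In relative configuration it is at least the equal, since concerted and stereospecific steps set all four centres. In absolute configuration the chosen plan is clearly stronger. The risk there lies in the bridge opening, here in the radical step.

Alternative 3: The cut is at C1–O and C4–O. In the forward key step, photosensitised oxygenation of the diene A7 adds dioxygen across C1 and C4 to give the endoperoxide A6, a transient 2,3-dioxabicyclo[2.2.2]octene. A7 would be made from shikimic acid A8 by esterification, 1,4-elimination of the C3 hydroxyl and monosilylation. O–O reduction of A6 then gives the cis-1,4-diol.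
- In favour: the chiral pool supplies the ring, all seven carbons and the trans C5/C6 oxygens in the right absolute sense. Two C–O bonds form cis across the ring in one metal-free step.
- Against it here: each face of A7 carries one substituent, so facial selectivity depends on hydroxyl direction. The bridgehead C–H next to the O–O bond invites Kornblum–DeLaMare rearrangement. After reduction O1 must be methylated in the presence of O4 and O5, the ester still has to be reduced, and the trans-diol must be monosilylated selectively. Peroxides are a hazard on scale.
- Comparison: in the source of absolute configuration (chiral pool against reagent control) it is the equal of the chosen plan. It is better in that no C–C bond has to be made. It is weaker in oxygen differentiation, because the chosen plan brings the methyl ether in with 1, and it is unlikely to be shorter.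

Key step: step 10

Remarks on the chemistry (one line each):
- Ring positions: C1 (CH–OMe), C2 (=CH), C3 (=C), C4 (CH–OH), C5 (CH–OBz), C6 (CH–OH), C7 (exocyclic CH2).
- A plain bis(trifluoroethyl) phosphonoacetate can supply only C3 and one carbonyl carbon, leaving C7 without a source; the C3/C4/C7 unit is therefore brought in by 10 in an E-selective olefination, its ester carbon becoming C7 and its alkoxymethyl arm C4.
- A C7 benzoate would sit β to the enolate carbon C3 formed when the enal is reduced and would be expelled; C7 is carried as a silyl ether through the key step and benzoylated last.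
- O4 and O5 share the 4-methoxybenzyl group so that one oxidative deprotection frees both without touching the alkene; a benzyl ether at O5 could not be removed cleanly beside the C2=C3 bond.
- Assumption: 2 and 8 are taken as catalogue compounds.

## Route

Step 1
Reactants: 1 allyl methyl ether (3-methoxyprop-1-ene); 2 2-[(4-methoxybenzyl)oxy]acetaldehyde
Product: 5 (2S,3S)-3-methoxy-1-[(4-methoxybenzyl)oxy]pent-4-en-2-ol, via (Z)-3-methoxyallyllithium 3 (not isolated), via (Z)-methoxyallyl-diisopinocampheylborane 4 (not isolated)
Conditions: 1, s-BuLi, THF, −78 °C; (+)-Ipc2BOMe; BF3·OEt2; 2, −78 °C; then NaOH, H2O2, rt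
Reagents that add atoms: none
Why: Asymmetric (Z)-γ-alkoxyallylboration: chelation-controlled lithiation gives the Z allyl unit, which is transferred to boron and adds through a chair-like Zimmerman–Traxler transition state, so C1 and C6 should come out syn. The isopinocampheyl groups (from (−)-α-pinene) are expected to direct attack to the Re face of 2, which gives the (2S,3S) isomer.

Step 2
Reactants: 5 (2S,3S)-3-methoxy-1-[(4-methoxybenzyl)oxy]pent-4-en-2-ol
Product: 6 tert-butyl{[(2S,3S)-3-methoxy-1-[(4-methoxybenzyl)oxy]pent-4-en-2-yl]oxy}dimethylsilane
Conditions: TBSOTf, 2,6-lutidine, CH2Cl2, −78 to 0 °C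
Reagents that add atoms: tert-butyldimethylsilyl trifluoromethanesulfonate (TBSOTf), CC(C)(C)[Si](C)(C)OS(=O)(=O)C(F)(F)F
Why: O-Silylation of a hindered secondary alcohol with a silyl triflate and a hindered base; no stereocentre is touched. The bulky, non-chelating silyl ether at O6 is the control element for the key step.

Step 3
Reactants: 6 tert-butyl{[(2S,3S)-3-methoxy-1-[(4-methoxybenzyl)oxy]pent-4-en-2-yl]oxy}dimethylsilane
Product: 7 (2R,3S)-3-[(tert-butyldimethylsilyl)oxy]-2-methoxy-4-[(4-methoxybenzyl)oxy]butanal
Conditions: K2OsO4·2H2O (cat.), NaIO4, 2,6-lutidine, dioxane/H2O, rt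
Reagents that add atoms: sodium periodate, [Na+].[O-]I(=O)(=O)=O; water, O (either may supply the new carbonyl oxygen, which reaches the substrate through the osmium catalyst)
Why: Lemieux–Johnson oxidative cleavage of the terminal alkene, chosen over ozonolysis because the electron-rich 4-methoxybenzyl arene is sensitive to ozone. The lutidine buffer limits epimerisation at the α-methoxy carbon, and 7 is used crude.

Step 4
Reactants: 8 ethyl 2-(diethoxyphosphoryl)acrylate; 9 4-methoxybenzyl alcohol
Product: 10 ethyl 2-(diethoxyphosphoryl)-3-[(4-methoxybenzyl)oxy]propanoate (racemic)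
Conditions: 9, NaH, THF, 0 °C; 8 added slowly; then AcOH
Reagents that add atoms: none
Why: Oxa-Michael addition of the alkoxide to the doubly activated acrylate gives the stabilised phosphonate carbanion, which is protonated on quench; slow addition of 8 keeps the carbanion from adding to a second acrylate. The new stereocentre is racemic and becomes sp2 in step 5.

Step 5
Reactants: 7 (2R,3S)-3-[(tert-butyldimethylsilyl)oxy]-2-methoxy-4-[(4-methoxybenzyl)oxy]butanal; 10 ethyl 2-(diethoxyphosphoryl)-3-[(4-methoxybenzyl)oxy]propanoate
Product: 11 ethyl (2E,4S,5S)-5-[(tert-butyldimethylsilyl)oxy]-4-methoxy-6-[(4-methoxybenzyl)oxy]-2-{[(4-methoxybenzyl)oxy]methyl}hex-2-enoate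
Conditions: LiCl, DBU, MeCN, 0 °C to rt
Reagents that add atoms: none
Why: Horner–Wadsworth–Emmons olefination under Masamune–Roush conditions. With a diethyl phosphonate and a lithium/amine base the adducts are expected to equilibrate and collapse to the isomer with the ester trans to the bulky C1 substituent (E), which puts the alkoxymethyl arm (future C4) cis to C1. The weak base is chosen to spare the α-methoxy stereocentre and the β-silyloxy group.

Step 6
Reactants: 11 ethyl (2E,4S,5S)-5-[(tert-butyldimethylsilyl)oxy]-4-methoxy-6-[(4-methoxybenzyl)oxy]-2-{[(4-methoxybenzyl)oxy]methyl}hex-2-enoate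
Product: 12 (2Z,4S,5S)-5-[(tert-butyldimethylsilyl)oxy]-4-methoxy-6-[(4-methoxybenzyl)oxy]-2-{[(4-methoxybenzyl)oxy]methyl}hex-2-en-1-ol
Conditions: i-Bu2AlH, CH2Cl2, −78 °C; then aq. potassium sodium tartrate
Reagents that add atoms: none
Why: 1,2-Reduction of a conjugated ester to the allylic alcohol by an aluminium hydride at low temperature; ethers and the alkene geometry are unaffected (the descriptor changes from E to Z only because the priorities change).

Step 7
Reactants: 12 (2Z,4S,5S)-5-[(tert-butyldimethylsilyl)oxy]-4-methoxy-6-[(4-methoxybenzyl)oxy]-2-{[(4-methoxybenzyl)oxy]methyl}hex-2-en-1-ol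
Product: 13 (2E,4S,5S)-1,5-bis[(tert-butyldimethylsilyl)oxy]-4-methoxy-6-[(4-methoxybenzyl)oxy]-2-{[(4-methoxybenzyl)oxy]methyl}hex-2-ene
Conditions: TBSCl, imidazole, CH2Cl2, 0 °C to rt
Reagents that add atoms: tert-butyldimethylsilyl chloride (TBSCl), CC(C)(C)[Si](C)(C)Cl
Why: O-Silylation of a primary allylic alcohol. It gives O7 an ether that is a poor leaving group under the reducing conditions of step 10 and is removed together with the O6 silyl group in step 12.

Step 8
Reactants: 13 (2E,4S,5S)-1,5-bis[(tert-butyldimethylsilyl)oxy]-4-methoxy-6-[(4-methoxybenzyl)oxy]-2-{[(4-methoxybenzyl)oxy]methyl}hex-2-ene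
Product: 14 (2E,4S,5S)-5-[(tert-butyldimethylsilyl)oxy]-2-{[(tert-butyldimethylsilyl)oxy]methyl}-4-methoxyhex-2-ene-1,6-diol
Conditions: DDQ, CH2Cl2/pH 7 buffer, 0 °C to rt
Reagents that add atoms: none
Why: Oxidative cleavage of both 4-methoxybenzyl ethers (benzylic hydride abstraction, then hydrolysis of the oxocarbenium ion). The trisubstituted alkene, the silyl ethers and the methyl ether are inert, and the neutral buffer guards against silyl migration.

Step 9
Reactants: 14 (2E,4S,5S)-5-[(tert-butyldimethylsilyl)oxy]-2-{[(tert-butyldimethylsilyl)oxy]methyl}-4-methoxyhex-2-ene-1,6-diol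
Product: 15 (2Z,4S,5R)-5-[(tert-butyldimethylsilyl)oxy]-2-{[(tert-butyldimethylsilyl)oxy]methyl}-4-methoxyhex-2-enedial
Conditions: Dess–Martin periodinane, NaHCO3, CH2Cl2, 0 °C to rt
Reagents that add atoms: none
Why: Dess–Martin oxidation of both primary alcohols at once under buffered, amine-free conditions. Amine bases are avoided because they could trigger loss of methoxide β to the C5 aldehyde, epimerisation at C6 or Z-to-E isomerisation of the enal; 15 is used at once.

Step 10
Reactants: 15 (2Z,4S,5R)-5-[(tert-butyldimethylsilyl)oxy]-2-{[(tert-butyldimethylsilyl)oxy]methyl}-4-methoxyhex-2-enedial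
Product: 16 (1R,2R,5S,6S)-6-[(tert-butyldimethylsilyl)oxy]-3-{[(tert-butyldimethylsilyl)oxy]methyl}-5-methoxycyclohex-3-ene-1,2-diol
Conditions: SmI2 (3 equiv), t-BuOH, THF, −78 °C to rt, 15 added slowly; then aq. NaHCO3
Reagents that add atoms: none
Why: Pinacol-type reductive cyclisation of a dialdehyde by divalent samarium, the known way from 1,6-dialdehydes to cis-cyclohexane-1,2-diols, here with an enal as one partner. Single-electron transfer to the samarium-bound carbonyls gives ketyl radical anions, the conjugated C4 aldehyde being reduced first to an allyl-type ketyl; this bonds through its carbonyl carbon to C5 while both oxygens sit on samarium, and a second electron transfer completes a dialkoxide of trivalent samarium that is protonated on work-up. The closure is formally a 6-exo-trig attack of the C4 ketyl on the C5 carbonyl and forms the six-membered carbocycle C1–C6; bonding through the enal β-carbon C2 would need a four-membered ring and is excluded. C4 and C5 should become cis because the two oxygens are tied into one samarium-bridged chelate in the bond-forming transition state. The new C5–O bond is expected anti to the C6 silyloxy group, since that bulky, non-chelating group and its C–O dipole stay away from the samarium-bound oxygen at C5; C1 and C6 are not touched. The step needs the pinacol mode to outrun conjugate reduction, β-elimination and intermolecular coupling: the Z alkene holds C4 within reach of C5, both oxygen substituents flanking the enal (C1–OMe and C7–OSi) are ethers and so poor leaving groups, no hexamethylphosphoramide is used, and 15 meets an excess of SmI2 at −78 °C.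

Step 11
Reactants: 16 (1R,2R,5S,6S)-6-[(tert-butyldimethylsilyl)oxy]-3-{[(tert-butyldimethylsilyl)oxy]methyl}-5-methoxycyclohex-3-ene-1,2-diol; 17 benzoyl chloride
Product: 19 (1R,2R,5S,6R)-6-[(tert-butyldimethylsilyl)oxy]-3-{[(tert-butyldimethylsilyl)oxy]methyl}-2-hydroxy-5-methoxycyclohex-3-en-1-yl benzoate, via 4,5-O-dibutylstannylene acetal 18 (not isolated)
Conditions: Bu2SnO, toluene, reflux (−H2O); then 17, 0 °C to rt
Reagents that add atoms: none
Why: Stannylene-acetal-mediated regioselective acylation of a cis-1,2-diol. In the favoured half-chair O5 is equatorial and O4 pseudoaxial (which also relieves allylic 1,2-strain with the C3 substituent), and the tin acetal activates the equatorial oxygen. The 4,5-diol is the only free diol, so only one stannylene can form.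

Step 12
Reactants: 19 (1R,2R,5S,6R)-6-[(tert-butyldimethylsilyl)oxy]-3-{[(tert-butyldimethylsilyl)oxy]methyl}-2-hydroxy-5-methoxycyclohex-3-en-1-yl benzoate
Product: 20 (1R,2R,5S,6R)-2,6-dihydroxy-3-(hydroxymethyl)-5-methoxycyclohex-3-en-1-yl benzoate
Conditions: HF·pyridine, pyridine, THF, 0 °C to rt
Reagents that add atoms: none
Why: Fluoride-mediated cleavage of both silyl ethers under mildly acidic, buffered conditions. Basic Bu4NF is avoided because the C5 benzoate is flanked by hydroxyls and could migrate.

Step 13
Reactants: 20 (1R,2R,5S,6R)-2,6-dihydroxy-3-(hydroxymethyl)-5-methoxycyclohex-3-en-1-yl benzoate; 17 benzoyl chloride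
Product: 21 (1R,2R,5S,6R)-3-[(benzoyloxy)methyl]-2,6-dihydroxy-5-methoxycyclohex-3-en-1-yl benzoate (CNP0349013.6)
Conditions: 17 (1.05 equiv), 2,4,6-collidine, CH2Cl2, −78 to −40 °C
Reagents that add atoms: none
Why: Selective acylation of the primary allylic hydroxyl by an acid chloride with a hindered base at low temperature; the two secondary hydroxyls are flanked by substituents and react more slowly. The weak, non-nucleophilic base at low temperature should not move the C5 benzoate.

## Compound list

1 | allyl methyl ether (3-methoxyprop-1-ene) | COCC=C | starting material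
2 | 2-[(4-methoxybenzyl)oxy]acetaldehyde | O=CCOCc1ccc(OC)cc1 | starting material
3 | (Z)-3-methoxyallyllithium | [Li]C/C=C\OC | intermediate
4 | [(Z)-3-methoxyallyl]diisopinocampheylborane, isopinocampheyl groups from (−)-α-pinene | CO/C=C\CB([C@H]1C[C@H]2C[C@@H]([C@@H]1C)C2(C)C)[C@H]1C[C@H]2C[C@@H]([C@@H]1C)C2(C)C | intermediate
5 | (2S,3S)-3-methoxy-1-[(4-methoxybenzyl)oxy]pent-4-en-2-ol | C=C[C@H](OC)[C@@H](O)COCc1ccc(OC)cc1 | intermediate
6 | tert-butyl{[(2S,3S)-3-methoxy-1-[(4-methoxybenzyl)oxy]pent-4-en-2-yl]oxy}dimethylsilane | C=C[C@H](OC)[C@@H](O[Si](C)(C)C(C)(C)C)COCc1ccc(OC)cc1 | intermediate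
7 | (2R,3S)-3-[(tert-butyldimethylsilyl)oxy]-2-methoxy-4-[(4-methoxybenzyl)oxy]butanal | O=C[C@H](OC)[C@@H](O[Si](C)(C)C(C)(C)C)COCc1ccc(OC)cc1 | intermediate
8 | ethyl 2-(diethoxyphosphoryl)acrylate | C=C(C(=O)OCC)P(=O)(OCC)OCC | starting material
9 | 4-methoxybenzyl alcohol | COc1ccc(CO)cc1 | starting material
10 | ethyl 2-(diethoxyphosphoryl)-3-[(4-methoxybenzyl)oxy]propanoate (racemic) | CCOC(=O)C(COCc1ccc(OC)cc1)P(=O)(OCC)OCC | intermediate
11 | ethyl (2E,4S,5S)-5-[(tert-butyldimethylsilyl)oxy]-4-methoxy-6-[(4-methoxybenzyl)oxy]-2-{[(4-methoxybenzyl)oxy]methyl}hex-2-enoate | CCOC(=O)/C(COCc1ccc(OC)cc1)=C/[C@H](OC)[C@@H](O[Si](C)(C)C(C)(C)C)COCc1ccc(OC)cc1 | intermediate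
12 | (2Z,4S,5S)-5-[(tert-butyldimethylsilyl)oxy]-4-methoxy-6-[(4-methoxybenzyl)oxy]-2-{[(4-methoxybenzyl)oxy]methyl}hex-2-en-1-ol | OC/C(COCc1ccc(OC)cc1)=C/[C@H](OC)[C@@H](O[Si](C)(C)C(C)(C)C)COCc1ccc(OC)cc1 | intermediate
13 | (2E,4S,5S)-1,5-bis[(tert-butyldimethylsilyl)oxy]-4-methoxy-6-[(4-methoxybenzyl)oxy]-2-{[(4-methoxybenzyl)oxy]methyl}hex-2-ene | CC(C)(C)[Si](C)(C)OC/C(COCc1ccc(OC)cc1)=C/[C@H](OC)[C@@H](O[Si](C)(C)C(C)(C)C)COCc1ccc(OC)cc1 | intermediate
14 | (2E,4S,5S)-5-[(tert-butyldimethylsilyl)oxy]-2-{[(tert-butyldimethylsilyl)oxy]methyl}-4-methoxyhex-2-ene-1,6-diol | CC(C)(C)[Si](C)(C)OC/C(CO)=C/[C@H](OC)[C@@H](O[Si](C)(C)C(C)(C)C)CO | intermediate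
15 | (2Z,4S,5R)-5-[(tert-butyldimethylsilyl)oxy]-2-{[(tert-butyldimethylsilyl)oxy]methyl}-4-methoxyhex-2-enedial | O=C/C(CO[Si](C)(C)C(C)(C)C)=C\[C@H](OC)[C@@H](O[Si](C)(C)C(C)(C)C)C=O | intermediate
16 | (1R,2R,5S,6S)-6-[(tert-butyldimethylsilyl)oxy]-3-{[(tert-butyldimethylsilyl)oxy]methyl}-5-methoxycyclohex-3-ene-1,2-diol | CO[C@H]1C=C(CO[Si](C)(C)C(C)(C)C)[C@@H](O)[C@@H](O)[C@@H]1O[Si](C)(C)C(C)(C)C | intermediate
17 | benzoyl chloride | O=C(Cl)c1ccccc1 | starting material
18 | 4,5-O-dibutylstannylene acetal of 16 | CO[C@H]1C=C(CO[Si](C)(C)C(C)(C)C)[C@H]2O[Sn](CCCC)(CCCC)O[C@H]2[C@@H]1O[Si](C)(C)C(C)(C)C | intermediate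
19 | (1R,2R,5S,6R)-6-[(tert-butyldimethylsilyl)oxy]-3-{[(tert-butyldimethylsilyl)oxy]methyl}-2-hydroxy-5-methoxycyclohex-3-en-1-yl benzoate | CO[C@H]1C=C(CO[Si](C)(C)C(C)(C)C)[C@@H](O)[C@@H](OC(=O)c2ccccc2)[C@@H]1O[Si](C)(C)C(C)(C)C | intermediate
20 | (1R,2R,5S,6R)-2,6-dihydroxy-3-(hydroxymethyl)-5-methoxycyclohex-3-en-1-yl benzoate | CO[C@H]1C=C(CO)[C@@H](O)[C@@H](OC(=O)c2ccccc2)[C@@H]1O | intermediate
21 | (1R,2R,5S,6R)-3-[(benzoyloxy)methyl]-2,6-dihydroxy-5-methoxycyclohex-3-en-1-yl benzoate (CNP0349013.6) | CO[C@H]1C=C(COC(=O)c2ccccc2)[C@@H](O)[C@@H](OC(=O)c2ccccc2)[C@@H]1O | target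

## Step count and least certain steps

Total step count: 13 (twelve in the main line plus the preparation of 10). Longest linear sequence: 12 steps (steps 1–3 and 5–13).

Step 10 (key step). The ketyl derived from the enal may be diverted before the ring closes: by conjugate reduction, by loss of methoxide from C1 after a second electron transfer, by rotation about the C2–C3 bond of the delocalised radical (the E form cannot close), or by intermolecular coupling. Facial control at C5 may also be incomplete, because a silyl ether steers only by bulk and dipole. The fallback forms the same ring by metathesis and sets the diol by osmylation. It sets out from 15: double Wittig methylenation (Ph3P=CH2 from Ph3PCH3Br and KN(SiMe3)2, THF, −78 to 0 °C) gives the triene F1. Ring-closing metathesis with second-generation Grubbs catalyst (CH2Cl2, 40 °C) joins C4 and C5 as an alkene and gives the cyclohexa-1,3-diene F2. OsO4-catalysed dihydroxylation (N-methylmorpholine N-oxide, acetone/H2O) of the less substituted C4=C5 bond, anti to the allylic C6 silyloxy group, comes back to the route at 16.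

Step 5. The E preference may be eroded, because the α-alkoxymethyl group on the phosphonate and the α-alkoxy aldehyde both speed collapse of the first adducts. Base may also epimerise C1 or eliminate the β-silyloxy group in 7. The fallback makes the C2=C3 bond by metathesis and bypasses 7. It sets out from 6 and 10: Horner–Wadsworth–Emmons reaction of 10 with aqueous formaldehyde (K2CO3) gives ethyl 2-{[(4-methoxybenzyl)oxy]methyl}prop-2-enoate F3. Cross-metathesis of 6 with excess F3 (second-generation Hoveyda–Grubbs catalyst, toluene, 80 °C) should give the E-enoate under thermodynamic control and comes back at 11.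

Step 11. Acylation may fall on O4 as well as, or instead of, O5 if the two bulky silyl ethers distort the half-chair or the stannylene reacts through its pseudoaxial oxygen. The fallback blocks O4 temporarily by the known axial-selective opening of an orthoester. It sets out from 16: trimethyl orthoacetate with catalytic camphorsulfonic acid gives the cyclic orthoacetate F4. Brief treatment with aqueous acetic acid opens it to the pseudoaxial 4-O-acetate F5. Acylation with 17 in pyridine gives the 4-O-acetyl-5-O-benzoate F6. HCl in methanol removes the acetate faster than the benzoate, cleaves both silyl ethers, and comes back at 20.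

Step 13. Over-acylation at O4 or O6, or base-induced migration of the C5 benzoate in the unprotected triol, may lower selectivity. The fallback changes the order so that fewer hydroxyls are free when the primary benzoate goes on. It sets out from 19: mild acid methanolysis (pyridinium p-toluenesulfonate, MeOH) removes only the primary allylic silyl ether and gives the 7-hydroxy compound F7. Acylation with 17 in pyridine at 0 °C gives the 6-O-silyl derivative of the target F8. HF·pyridine then comes back at 21.

## Further compounds

F1 | step 10 | (3S,4S,5E)-3-[(tert-butyldimethylsilyl)oxy]-6-{[(tert-butyldimethylsilyl)oxy]methyl}-4-methoxyocta-1,5,7-triene | C=C/C(CO[Si](C)(C)C(C)(C)C)=C\[C@H](OC)[C@@H](O[Si](C)(C)C(C)(C)C)C=C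
F2 | step 10 | tert-butyl{[(1S,6S)-4-{[(tert-butyldimethylsilyl)oxy]methyl}-6-methoxycyclohexa-2,4-dien-1-yl]oxy}dimethylsilane | CO[C@H]1C=C(CO[Si](C)(C)C(C)(C)C)C=C[C@@H]1O[Si](C)(C)C(C)(C)C
F3 | step 5 | ethyl 2-{[(4-methoxybenzyl)oxy]methyl}prop-2-enoate | C=C(COCc1ccc(OC)cc1)C(=O)OCC
F4 | step 11 | cyclic methyl orthoacetate of 16 across O4 and O5 (either configuration at the orthoester carbon) | CO[C@H]1C=C(CO[Si](C)(C)C(C)(C)C)[C@H]2OC(C)(OC)O[C@H]2[C@@H]1O[Si](C)(C)C(C)(C)C
F5 | step 11 | 4-O-acetate of 16 (acetate on the allylic oxygen at C4, C5–OH free) | CO[C@H]1C=C(CO[Si](C)(C)C(C)(C)C)[C@@H](OC(C)=O)[C@@H](O)[C@@H]1O[Si](C)(C)C(C)(C)C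
F6 | step 11 | 4-O-acetyl-5-O-benzoyl derivative of 16 | CO[C@H]1C=C(CO[Si](C)(C)C(C)(C)C)[C@@H](OC(C)=O)[C@@H](OC(=O)c2ccccc2)[C@@H]1O[Si](C)(C)C(C)(C)C
F7 | step 13 | 19 without its primary silyl ether (C7–OH and C4–OH free, O6 silylated, O5 benzoylated) | CO[C@H]1C=C(CO)[C@@H](O)[C@@H](OC(=O)c2ccccc2)[C@@H]1O[Si](C)(C)C(C)(C)C
F8 | step 13 | 6-O-(tert-butyldimethylsilyl) derivative of 21 | CO[C@H]1C=C(COC(=O)c2ccccc2)[C@@H](O)[C@@H](OC(=O)c2ccccc2)[C@@H]1O[Si](C)(C)C(C)(C)C
A1 | alternative 1 | ethyl (5S,6R)-5,6-dihydroxycyclohexa-1,3-diene-1-carboxylate | CCOC(=O)C1=CC=C[C@H](O)[C@@H]1O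
A2 | alternative 1 | ethyl benzoate | CCOC(=O)c1ccccc1
A3 | alternative 2 | endo 7-oxabicyclo[2.2.1]hept-5-ene 2,3-carbonate with bridgehead benzoyloxymethyl group (racemic adduct, needed enantiomer drawn) | O=C(OC[C@@]12C=C[C@@H](O1)[C@@H]3OC(=O)O[C@H]23)c4ccccc4
A4 | alternative 2 | furfuryl benzoate | O=C(OCc1ccco1)c1ccccc1
A5 | alternative 2 | vinylene carbonate | O=C1OC=CO1
A6 | alternative 3 | methyl 2,3-dioxabicyclo[2.2.2]oct-5-ene-5-carboxylate bearing 7-hydroxy and 8-(tert-butyldimethylsilyl)oxy groups | COC(=O)C1=C[C@@H]2OO[C@H]1[C@@H](O)[C@@H]2O[Si](C)(C)C(C)(C)C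
A7 | alternative 3 | methyl (3R,4R)-4-[(tert-butyldimethylsilyl)oxy]-3-hydroxycyclohexa-1,5-diene-1-carboxylate | COC(=O)C1=C[C@@H](O)[C@H](O[Si](C)(C)C(C)(C)C)C=C1
A8 | alternative 3 | (−)-shikimic acid | OC(=O)C1=C[C@@H](O)[C@@H](O)[C@H](O)C1
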